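The dimer is cut at its single inter-unit bond C15–C12′, which ties the γ-carbon of the dienyl butenolide ring to the carbon beside the transposed C13′=C14′ butenolide ring. The key step exploits this feature: it is what a C15 furanolate leaves when it attacks C12′ of andrographolide and the allylic C14′ oxygen departs, so both C20 halves come from andrographolide with all decalin rings and stereocentres intact. One half is dehydrated to the dienyl butenolide and turned into a 2-silyloxyfuran; the other keeps its E-alkylidene lactone as the 14-acetate. A Lewis-acid vinylogous Mukaiyama–Michael addition with acetate loss forms the bond, both new stereocentres and the second butenolide in one operation; acetonides mask the diols.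

Key step: step 6

Assumption: atoms carry the usual ent-labdane numbering of andrographolide (C14 carbinol carbon, C15 lactone OCH2, C16 lactone carbonyl, C17 exocyclic methylene, C19 CH2OH); primed locants belong to the half that derives from the acetate.

Step 1
Reactants: 1 andrographolide
Product: 2 3,19-O-isopropylideneandrographolide
Conditions: 2,2-dimethoxypropane, PPTS (cat.), toluene–DMSO, 80 °C
Reagents that add atoms: 2,2-dimethoxypropane, COC(C)(C)OC
Why: Acid-catalysed transketalisation (acetonide formation) closes a 1,3-dioxane across the 1,3-related C3 and C19 hydroxyls, while the isolated allylic 14-OH cannot form a cyclic ketal and stays free, and no stereocentre is touched.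

Step 2
Reactants: 2 3,19-O-isopropylideneandrographolide
Product: 3 14-O-acetyl-3,19-O-isopropylideneandrographolide (14S)
Conditions: Ac2O (1.5 equiv), pyridine, DMAP (cat.), CH2Cl2, −10 to 0 °C; pH 7 buffer quench
Reagents that add atoms: acetic anhydride, CC(=O)OC(C)=O
Why: DMAP-catalysed O-acylation of the only free hydroxyl keeps the 14S configuration because the C14–O bond is not broken, and the low temperature and weak base hold back the E1cB-type loss of acetic acid from the product (which would in any case give compound 5, usable in step 5).

Step 3
Reactants: 1 andrographolide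
Product: 4 14-deoxy-11,12-didehydroandrographolide
Conditions: neutral Al2O3, pyridine, reflux
Reagents that add atoms: none
Why: Alumina-promoted vinylogous 1,4-dehydration removes H-11 and the allylic 14-hydroxyl, so the double bonds move to C11=C12 and C13=C14 and give the conjugated dienyl butenolide, with the new disubstituted alkene taking the less strained E geometry.

Step 4
Reactants: 4 14-deoxy-11,12-didehydroandrographolide
Product: 5 3,19-O-isopropylidene-14-deoxy-11,12-didehydroandrographolide
Conditions: 2,2-dimethoxypropane, PPTS (cat.), CH2Cl2–acetone, rt
Reagents that add atoms: 2,2-dimethoxypropane, COC(C)(C)OC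
Why: The same acid-catalysed acetonide formation masks the 3,19-diol so that the silyl triflate of the next step meets no free hydroxyl, and the diene, the butenolide and the stereocentres are inert to PPTS at room temperature.

Step 5
Reactants: 5 3,19-O-isopropylidene-14-deoxy-11,12-didehydroandrographolide
Product: 6 2-(triisopropylsilyloxy)furan of the dienyl half
Conditions: TIPSOTf (1.2 equiv), Et3N (2 equiv), CH2Cl2, 0 °C; quick filtration through Et3N-deactivated silica
Reagents that add atoms: triisopropylsilyl trifluoromethanesulfonate, CC(C)[Si](C(C)C)(C(C)C)OS(=O)(=O)C(F)(F)F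
Why: Soft enolisation of the butenolide (O-silylation of the carbonyl followed by loss of a γ-proton from C15 to the amine) gives the aromatic 2-silyloxyfuran, the standard way to such furans, and the bulky silyl group makes the product stable enough to isolate.

Step 6
Reactants: 3 14-O-acetyl-3,19-O-isopropylideneandrographolide; 6 2-(triisopropylsilyloxy)furan of the dienyl half (1.3 equiv)
Product: 8 bis(3,19-O-isopropylidene) derivative of the target (15R,12′S), via silyl ketene acetal Michael adduct 7 (not isolated)
Conditions: Sc(OTf)3 (10 mol %), 2,6-di-tert-butyl-4-methylpyridine (20 mol %), 4 Å MS, CH2Cl2, −78 to −40 °C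
Reagents that add atoms: none
Why: Sc(OTf)3 activates the lactone carbonyl of 3, the 2-silyloxyfuran 6 attacks the exocyclic β-carbon C12′ through its 5-position (C15) with silyl transfer to give the silyl ketene acetal 7, and 7 expels the β-acetate at C14′ as triisopropylsilyl acetate, which creates the C13′=C14′ butenolide while the nucleophile half returns to its α-dienyl butenolide. The closest known reaction types are the vinylogous Mukaiyama–Michael addition of 2-silyloxyfurans to α-alkylidene carbonyl compounds and the allylic substitution of Morita–Baylis–Hillman acetates by 2-silyloxyfurans, and hetero-nucleophiles are known to replace the 14-acetate of andrographolide esters at C12 in the same addition–elimination sense. No ring is closed, since the step only joins the two C20 chains through the C15–C12′ bond. C12′ (S) is controlled by the 14′S acetate, whose C–O bond stands almost perpendicular to the plane of the rigid E-alkylidene lactone, so that the furan should add to the opposite (Si) face of C12′ in a net anti SN2′ course. C15 (R) is controlled by the relative topicity of the open transition state, in which an antiperiplanar approach that puts the small C15–H between C13′ and the C11′ methylene and the silyloxy-bearing flank in the sector next to the vinylic hydrogen pairs the Si face of C15 with the Si face of C12′ as required. The step further needs bonding at C15 and not at C11 or C13, which the usual 5-selectivity of 2-silyloxyfurans, the substituted α-carbon C13 and the hindered C11 beside the decalin secure, and it needs the acetonides, the exocyclic methylenes and the silyloxyfuran to outlast the Lewis acid, which the low temperature and the hindered pyridine buffer secure.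

Step 7
Reactants: 8 bis(3,19-O-isopropylidene) derivative of the target
Product: 9 target CNP0220272.2
Conditions: AcOH–H2O (7:3), rt
Reagents that add atoms: none
Why: Mild acid-catalysed ketal hydrolysis frees both 3,19-diols, and dilute acetic acid should leave the butenolides, the exocyclic methylenes and the C15 and C12′ centres (which can epimerise only through base-formed enolates) undisturbed.

Compound list

1 | andrographolide, (3E,4S)-3-{2-[(1R,4aS,5R,6R,8aS)-6-hydroxy-5-(hydroxymethyl)-5,8a-dimethyl-2-methylidenedecahydronaphthalen-1-yl]ethylidene}-4-hydroxyoxolan-2-one | C=C1CC[C@@H]2[C@](C)(CO)[C@H](O)CC[C@@]2(C)[C@@H]1C/C=C1/C(=O)OC[C@H]1O | starting material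
2 | 3,19-O-isopropylideneandrographolide (1,3-dioxane across O3 and O19, free 14S-OH, 12E-alkylidene lactone, decalin centres as in 1) | C=C1CC[C@@H]2[C@](C)(COC(C)(C)O3)[C@H]3CC[C@@]2(C)[C@@H]1C/C=C1/C(=O)OC[C@H]1O | intermediate
3 | 14-O-acetyl-3,19-O-isopropylideneandrographolide (14S acetate on the 12E-alkylidene lactone) | C=C1CC[C@@H]2[C@](C)(COC(C)(C)O3)[C@H]3CC[C@@]2(C)[C@@H]1C/C=C1/C(=O)OC[C@H]1OC(C)=O | intermediate
4 | 14-deoxy-11,12-didehydroandrographolide (11E-alkene conjugated with the 13(14)-butenolide, free 3,19-diol, decalin centres as in 1) | C=C1CC[C@@H]2[C@](C)(CO)[C@H](O)CC[C@@]2(C)[C@@H]1/C=C/C1=CCOC1=O | intermediate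
5 | 3,19-O-isopropylidene-14-deoxy-11,12-didehydroandrographolide | C=C1CC[C@@H]2[C@](C)(COC(C)(C)O3)[C@H]3CC[C@@]2(C)[C@@H]1/C=C/C1=CCOC1=O | intermediate
6 | 2-(triisopropylsilyloxy)furan bearing at its 3-position the (E)-vinyl link to C9 of the acetonide-protected decalin (silyl dienol ether of 5) | C=C1CC[C@@H]2[C@](C)(COC(C)(C)O3)[C@H]3CC[C@@]2(C)[C@@H]1/C=C/c1ccoc1O[Si](C(C)C)(C(C)C)C(C)C | intermediate
7 | silyl ketene acetal Michael adduct (C15–C12′ bond formed, 15R,12′S; lactone of the primed half as its O-triisopropylsilyl ketene acetal C13′=C16′; 14′S acetate still present; formed in the flask in step 6 and not isolated) | C=C1CC[C@@H]2[C@](C)(COC(C)(C)O3)[C@H]3CC[C@@]2(C)[C@@H]1/C=C/C1=C[C@H]([C@@H](C[C@@H]2C(=C)CC[C@@H]3[C@](C)(COC(C)(C)O4)[C@H]4CC[C@]32C)C2=C(O[Si](C(C)C)(C(C)C)C(C)C)OC[C@H]2OC(C)=O)OC1=O | intermediate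
8 | bis(3,19-O-isopropylidene) derivative of the target (15R,12′S; 11E-dienyl butenolide half joined at C15 to C12′ of the 13′(14′)-butenolide half) | C=C1CC[C@@H]2[C@](C)(COC(C)(C)O3)[C@H]3CC[C@@]2(C)[C@@H]1/C=C/C1=C[C@H]([C@@H](C[C@@H]2C(=C)CC[C@@H]3[C@](C)(COC(C)(C)O4)[C@H]4CC[C@]32C)C2=CCOC2=O)OC1=O | intermediate
9 | target CNP0220272.2: 14-deoxy-11,12-didehydroandrographolide unit bonded at C15 (R) to C12′ (S) of a 14′-deoxyandrographolide unit with a 13′(14′)-butenolide, both 3,19-diols free | C=C1CC[C@@H]2[C@](C)(CO)[C@H](O)CC[C@@]2(C)[C@@H]1/C=C/C1=C[C@H]([C@@H](C[C@@H]2C(=C)CC[C@@H]3[C@](C)(CO)[C@H](O)CC[C@]32C)C2=CCOC2=O)OC1=O | target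

Total step count: 7. Longest linear sequence: 5 steps (1 → 4 → 5 → 6 → 8 → 9); the electrophile branch (1 → 2 → 3) has 2 steps.

Steps most likely to fail

Step 6. The relative topicity of the union may be poorly controlled, so that the furan bonds through the wrong face of C15 while C12′ is still set correctly by the acetate. The fallback sets out from 3 and 6 under the conditions of step 6 and comes back at 8. It accepts the C15 epimer of compound 8 F1 and corrects it under thermodynamic control. C15 is the γ-carbon of a butenolide, so catalytic DBU in CH2Cl2 at 0 °C to rt should equilibrate F1 with 8 through the 2-oxyfuran, a known way of epimerising γ-substituted butenolides. C12′ has no acidifying group and should stay fixed. Compound 8 is separated and F1 is resubmitted.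

Step 5. The silyl dienol ether may be lost by hydrolysis during isolation, or enolisation may be incomplete. The fallback sets out from 5 and comes back at 8 without any silyl enol ether or Lewis acid. Deprotonation with LiN(SiMe3)2 in THF at −78 °C gives the lithium 2-furanolate of the dienyl half F2, and acetate 3 is then added at −78 °C. Conjugate addition at C12′ followed by E1cB loss of acetate, the course that amine and thiolate nucleophiles take with 14-acetylandrographolides, should give 8 directly.

Step 2. Base-induced loss of acetic acid from the product (vinylogous elimination to the dienyl butenolide) may compete with acylation. The fallback sets out from 1 and comes back at 3 with the two operations in reverse order and no amine base. Lipase-mediated transesterification (immobilised Candida antarctica lipase B, vinyl acetate, acetone, 40 °C) is a neutral acylation of the kind used for regioselective 14-O-acylation of andrographolide. It should give 14-O-acetylandrographolide F3. Acetonide formation with 2,2-dimethoxypropane and PPTS in CH2Cl2 then gives 3.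

Further compounds

F1 | step 6 | C15 epimer of compound 8 (15S,12′S) | C=C1CC[C@@H]2[C@](C)(COC(C)(C)O3)[C@H]3CC[C@@]2(C)[C@@H]1/C=C/C1=C[C@@H]([C@@H](C[C@@H]2C(=C)CC[C@@H]3[C@](C)(COC(C)(C)O4)[C@H]4CC[C@]32C)C2=CCOC2=O)OC1=O
F2 | step 5 | lithium 2-furanolate of the dienyl half | C=C1CC[C@@H]2[C@](C)(COC(C)(C)O3)[C@H]3CC[C@@]2(C)[C@@H]1/C=C/c1ccoc1[O-].[Li+]
F3 | step 2 | 14-O-acetylandrographolide | C=C1CC[C@@H]2[C@](C)(CO)[C@H](O)CC[C@@]2(C)[C@@H]1C/C=C1/C(=O)OC[C@H]1OC(C)=O
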